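**Plan**

1. Numbering: cyclohexanone ring C1 (CH carrying the hexenoyl carbonyl C1″), C2, C3 (C=O), C4 (CH carrying propenyl), C5, C6 (CH carrying the tetronate carbon C5′; tetronate atoms O1′, C2′–C4′).
2. Cuts, last to first: C1″–CH2 of the side chain (Grignard on an N-methoxy-N-methylamide), C3′–C4′ and O1′–C2′ of the tetronate (Dieckmann, O-acylation), C1–C2 (key step), C5′–C6 (Michael addition), C4–allyl and C4–C5 (acetoacetate chemistry).
3. Enabling feature: the C1″ and C3 carbonyls are 1,4-related across C1–C2, a bond between two enolate α-carbons. Tying C1″ to the C5′ oxygen as a γ-lactone (O–C1″–C1–C6–C5′) leaves C1 as the only enolisable site on that side, so oxidative coupling of the lactone ketene acetal with the C3 methyl-ketone enol ether closes ring C1–C6.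
4. Forward order: open chain (C2 to C6, C1, C1″) → lactate unit joined at C6 → γ-lactone → anodic closure of the cyclohexanone (cis-fused bicycle) → lactone opened, tetronate closed on C5′ → side chain added and ketal removed.
5. Stereochemistry: C5′ from (S)-lactic acid by self-regeneration of the stereocentre (dioxolanone, attack anti to tert-butyl); C6 from the topicity of the Michael addition to the (E)-enoate; C1 from the cis ring fusion of the key step; C4 by base equilibration to the equatorial epimer; the (E)-propenyl group is carried as allyl (so that only C2 is enolised) and isomerised once C3 is a ketal.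

Key step: step 8

Remarks on the chemistry: the atom labels of the target are used for every intermediate. Compounds 6–8 are racemic and 9–13 are mixtures of the two C4 epimers, which step 9 converges. Assumption: the Michael addition of step 5 follows the closed, lithium-bridged transition state usual for lithium ester enolates and (E)-enoates.

**Route**

Step 1
Reactants: 1 (S)-lactic acid; 2 pivalaldehyde
Product: 3 (2S,5S)-2-tert-butyl-5-methyl-1,3-dioxolan-4-one (cis)
Conditions: TsOH·H2O (cat.), H2SO4 (cat.), pentane, reflux with azeotropic removal of water; crystallisation from pentane at −78 °C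
Reagents that add atoms: none
Why: Acid-catalysed acetalisation under thermodynamic control should favour the cis-dioxolanone, in which the new acetal centre C2 carries tert-butyl on the same face as the C5 methyl group, and low-temperature crystallisation removes the trans isomer.

Step 2
Reactants: 4 allyl acetoacetate; 5 methyl (E)-4-bromobut-2-enoate
Product: 6 1-allyl 6-methyl (E)-2-acetylhex-4-enedioate (racemic)
Conditions: NaH (1.0 equiv), 4 (1.5 equiv), THF, 0 °C; then 5 (1.0 equiv), 0 °C → rt
Reagents that add atoms: none
Why: SN2 C-alkylation of the sodium enolate of the β-keto ester at the primary allylic bromide (acetoacetic ester alkylation) forms the C4–C5 bond, the excess of 4 suppressing double alkylation.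

Step 3
Reactants: 6 1-allyl 6-methyl (E)-2-acetylhex-4-enedioate
Product: 7 methyl (E)-5-acetylocta-2,7-dienoate (racemic at C4)
Conditions: Pd(PPh3)4 (3 mol %), THF, rt
Reagents that add atoms: none
Why: Oxidative addition of zerovalent palladium to the allyl ester, loss of CO2 and recombination of the enolate with the allylpalladium cation (Pd-catalysed decarboxylative allylation of the Tsuji–Trost type) place the allyl group regiospecifically on C4 under neutral conditions that leave the enoate alone.

Step 4
Reactants: 7 methyl (E)-5-acetylocta-2,7-dienoate
Product: 8 methyl (E)-5-(2-methyl-1,3-dioxolan-2-yl)octa-2,7-dienoate (racemic at C4)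
Conditions: Me3SiOCH2CH2OSiMe3 (1.5 equiv), Me3SiOTf (5 mol %), CH2Cl2, −78 → −20 °C; pyridine quench
Reagents that add atoms: 1,2-bis(trimethylsilyloxy)ethane, C[Si](C)(C)OCCO[Si](C)(C)C
Why: Silyl triflate-catalysed ketalisation under aprotic conditions masks the methyl ketone, which the lithium enolate of step 5 would otherwise attack or deprotonate, without isomerising the enoate.

Step 5
Reactants: 3 (2S,5S)-2-tert-butyl-5-methyl-1,3-dioxolan-4-one; 8 ketal enoate
Product: 9 methyl (3S)-3-[(2S,4R)-2-tert-butyl-4-methyl-5-oxo-1,3-dioxolan-4-yl]-5-(2-methyl-1,3-dioxolan-2-yl)oct-7-enoate (both C4 epimers)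
Conditions: LiN(iPr)2 (1.3 equiv), 3 (1.3 equiv), THF, −78 °C, 30 min; then 8, −78 °C; AcOH quench at −78 °C
Reagents that add atoms: none
Why: Michael addition of the lithium enolate of 3 to the (E)-enoate: the enolate is attacked anti to tert-butyl, so C6 takes the place of the lactic acid hydrogen with retention and C5′ gets the configuration the tetronate needs, while C6 should arise from the lithium-bridged transition state in which the ester carbonyl is chelated to the enolate lithium and the C5 chain lies anti to the enolate carbon, away from the dioxolanone ring.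

Step 6
Reactants: 9 Michael adduct
Product: 11 methyl (2R,3S)-3-(2-acetylpent-4-enyl)-2-methyl-5-oxooxolane-2-carboxylate (keto lactone; both C4 epimers), via ketal lactone 10 (not isolated)
Conditions: NaOMe (0.3 equiv), MeOH, 0 °C → rt; then 2 M aq. HCl, THF, rt
Reagents that add atoms: methanol, CO; water, O
Why: Methoxide opens the dioxolanone to the C5′ methyl ester with loss of pivalaldehyde, the freed tertiary alkoxide closes the γ-lactone onto the C1″ ester (transesterification and lactonisation), and the aqueous acid completes lactonisation and hydrolyses the dioxolane (acetal hydrolysis) without touching C5′ or C6.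

Step 7
Reactants: 11 keto lactone
Product: 12 methyl (2R,3S)-5-(tert-butyldimethylsilyloxy)-3-[2-(1-(tert-butyldimethylsilyloxy)ethenyl)pent-4-enyl]-2-methyl-2,3-dihydrofuran-2-carboxylate (bis-silyl derivative; both C4 epimers)
Conditions: LiN(iPr)2 (2.5 equiv), THF, −78 °C (11 added to the base); TBSCl (3 equiv), DMPU, −78 → 0 °C; pentane, cold aq. NaHCO3; used without chromatography
Reagents that add atoms: tert-butyldimethylsilyl chloride, CC(C)(C)[Si](C)(C)Cl
Why: Kinetic enolate formation and O-silylation: the amide base should remove a proton from the methyl group C2 and not the hindered tertiary C4–H (which, with allyl in place of propenyl, is not allylic), and from C1 as the only α-position of the lactone (the C5′ ester has no α-hydrogen), so both enol derivatives form with defined regiochemistry.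

Step 8
Reactants: 12 bis-silyl derivative
Product: 13 methyl (1R,3aR,7aS)-1-methyl-3,5-dioxo-6-(prop-2-enyl)octahydro-2-benzofuran-1-carboxylate (cis-fused keto lactone; both C4 epimers)
Conditions: undivided cell, reticulated vitreous carbon anode, Pt cathode, constant current 8 mA to 2.2 F/mol, LiClO4 (0.1 M), 2,6-lutidine (4 equiv), MeCN/i-PrOH 4:1, 0 °C → rt; then brief 1 M aq. HCl/THF wash
Reagents that add atoms: none
Why: The lactone silyl ketene acetal, the more electron-rich π-system, loses one electron at the anode and the radical cation, electrophilic at C1, is captured by the unsubstituted terminus C2 of the C3 silyl enol ether; the α-silyloxy radical at C3 is oxidised again and both silyl groups pass to isopropanol (reduced at the cathode to hydrogen and isopropoxide), which returns the lactone carbonyl and the C3 ketone. The closest known reaction type is the intramolecular anodic coupling of a ketene acetal radical cation with an enol ether (anodic olefin coupling), run here as a net two-electron coupling of two silyl enol derivatives to a 1,4-dicarbonyl compound. The carbocycle C1–C6 closes through C1–C2 in the 6-endo mode with respect to the enol ether (C2 and C3 both become ring atoms), attack at the oxygen-bearing C3 (5-exo) being electronically disfavoured. The only new stereocentre, C1, is set by C6: the four-atom tether C5–C4–C3–C2 can reach C1 of the planar five-membered radical cation only from the face on which C5 sits, so the cyclohexanone should be cis-fused to the lactone. The step needs C2 rather than C4 to react on the ketone side, which the kinetic enol ether of step 7 secures, and needs the enol ether to win over the allyl group, which its far higher nucleophilicity secures (allyl would be a 6-exo competitor where propenyl would be a 5-exo one). 2,6-Lutidine keeps the medium non-acidic so that both silyl enol derivatives survive until they are oxidised.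

Step 9
Reactants: 13 cis-fused keto lactone (C4 epimers)
Product: 14 methyl (1R,3aR,6R,7aS)-1-methyl-3,5-dioxo-6-(prop-2-enyl)octahydro-2-benzofuran-1-carboxylate (allyl at C4 cis to the substituents at C1 and C6)
Conditions: DBU (0.5 equiv), CH2Cl2, rt
Reagents that add atoms: none
Why: Base-mediated epimerisation under thermodynamic control: reversible enolisation of the C3 ketone towards C4 should funnel both epimers into the one with equatorial allyl, cis to C5′ at C6, because the chair with the quaternary C5′ equatorial and the lactone carbonyl C1″ axial is strongly preferred, while C1, α only to the far less acidic lactone carbonyl, is not touched by DBU.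

Step 10
Reactants: 14 keto lactone (single C4 epimer)
Product: 15 spiro-1,3-dioxolane ketal of 14 at C3
Conditions: Me3SiOCH2CH2OSiMe3 (1.5 equiv), Me3SiOTf (5 mol %), CH2Cl2, −78 → −20 °C; pyridine quench
Reagents that add atoms: 1,2-bis(trimethylsilyloxy)ethane, C[Si](C)(C)OCCO[Si](C)(C)C
Why: Aprotic silyl triflate-catalysed ketalisation protects C3 against the bases and organometallic reagents that follow and freezes the C4 configuration set in step 9.

Step 11
Reactants: 15 allyl ketal lactone
Product: 16 (E)-prop-1-enyl ketal lactone (C1 R, C4 S, C6 S, C5′ R)
Conditions: [CpRu(MeCN)(L)]PF6 (2 mol %; L = 2-(di-isopropylphosphino)-4-tert-butyl-1-methylimidazole, P,N-bound), acetone, rt; stopped when the terminal alkene is consumed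
Reagents that add atoms: none
Why: Transition-metal-catalysed alkene isomerisation by one position turns allyl into 1-propenyl; the (E) isomer is expected because the (Z) isomer would suffer allylic strain against the branched C4, further migration would need a trisubstituted alkene at the congested C4 and is slow, and with C3 as a ketal the alkene cannot be drawn into conjugation.

Step 12
Reactants: 16 propenyl ketal lactone
Product: 17 hydroxy amide: C3-ketal cyclohexane with C(=O)N(OMe)Me at C1, (R)-C(OH)(CH3)CO2Me at C6 and (E)-propenyl at C4, all cis
Conditions: Me(MeO)NH·HCl (3 equiv), AlMe3 (3 equiv), CH2Cl2, 0 °C → rt; aq. potassium sodium tartrate work-up; crude product used at once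
Reagents that add atoms: N,O-dimethylhydroxylamine hydrochloride, CNOC.Cl
Why: Aminolysis of the γ-lactone by the aluminium amide should be chemoselective because the lactone carbonyl on the secondary C1 is far more accessible than the methyl ester on the quaternary C5′, and it exposes the C5′ tertiary alcohol and the C1″ N-methoxy-N-methylamide without touching C1 or C6.

Step 13
Reactants: 17 hydroxy amide
Product: 18 O-propanoate of 17
Conditions: LiN(SiMe3)2 (1.1 equiv), THF, −78 °C; EtCOCl (1.2 equiv), −78 → 0 °C
Reagents that add atoms: propanoyl chloride, CCC(=O)Cl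
Why: O-acylation of the hindered tertiary alcohol through its lithium alkoxide; basic conditions avoid the acid-promoted relactonisation of the γ-hydroxy amide, and the alkoxide should not displace the amide nitrogen because ring closure would expel the far more basic amide anion.

Step 14
Reactants: 18 propanoate
Product: 19 tetronic acid amide: 4-hydroxy-3,5-dimethylfuran-2(5H)-one joined through C5′ (R) to C6, with the C1 amide and the C3 ketal in place
Conditions: LiN(SiMe3)2 (2.3 equiv), THF, −78 → 0 °C; 1 M aq. HCl to pH 2 at 0 °C, extraction
Reagents that add atoms: none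
Why: Dieckmann condensation: the propanoate enolate attacks the adjacent C5′ methyl ester in a 5-exo-trig closure to the 3-methyltetronic acid, driven by deprotonation of the acidic product; no bond to C5′ is broken, so its configuration is kept, and LiN(SiMe3)2 is too weak a base to enolise the tertiary amide at C1.

Step 15
Reactants: 19 tetronic acid amide; 20 (E)-5-bromopent-2-ene
Product: 22 target compound CNP0546498.1 (C1 R, C4 S, C6 S, C5′ R), via ketal ketone 21 (not isolated)
Conditions: 20, Mg turnings, THF, rt, giving (E)-CH3CH=CHCH2CH2MgBr, used at once; 19, THF, −20 → 0 °C, Grignard solution (3.5 equiv); then 1 M aq. HCl/THF, 0 °C → rt; chromatography on silica with 0.5 % AcOH in the eluent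
Reagents that add atoms: (E)-pent-3-enylmagnesium bromide (made from 20), C/C=C/CC[Mg]Br; water, O
Why: Grignard addition to the N-methoxy-N-methylamide: the first equivalent turns the tetronic acid into its unreactive magnesium salt, a further equivalent adds to the amide to give a chelated tetrahedral intermediate that cannot add again, and the aqueous acid of the work-up releases the C1″ ketone and hydrolyses the dioxolane (acetal hydrolysis) to the C3 ketone under conditions mild enough to leave C1, C4 and the position of the propenyl double bond unchanged.

**Compound list**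

1 | (S)-lactic acid | C[C@H](O)C(O)=O | starting material
2 | pivalaldehyde | CC(C)(C)C=O | starting material
3 | (2S,5S)-2-tert-butyl-5-methyl-1,3-dioxolan-4-one (cis) | C[C@@H]1O[C@H](C(C)(C)C)OC1=O | intermediate
4 | allyl acetoacetate (prop-2-enyl 3-oxobutanoate) | CC(=O)CC(=O)OCC=C | starting material
5 | methyl (E)-4-bromobut-2-enoate | COC(=O)/C=C/CBr | starting material
6 | 1-allyl 6-methyl (E)-2-acetylhex-4-enedioate, racemic | CC(=O)C(C/C=C/C(=O)OC)C(=O)OCC=C | intermediate
7 | methyl (E)-5-acetylocta-2,7-dienoate, racemic | CC(=O)C(CC=C)C/C=C/C(=O)OC | intermediate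
8 | methyl (E)-5-(2-methyl-1,3-dioxolan-2-yl)octa-2,7-dienoate, racemic | CC1(OCCO1)C(CC=C)C/C=C/C(=O)OC | intermediate
9 | methyl (3S)-3-[(2S,4R)-2-tert-butyl-4-methyl-5-oxo-1,3-dioxolan-4-yl]-5-(2-methyl-1,3-dioxolan-2-yl)oct-7-enoate, both C4 epimers | COC(=O)C[C@H](CC(CC=C)C1(C)OCCO1)[C@](C)(C(=O)O2)O[C@@H]2C(C)(C)C | intermediate
10 | methyl (2R,3S)-2-methyl-3-[2-(2-methyl-1,3-dioxolan-2-yl)pent-4-enyl]-5-oxooxolane-2-carboxylate, both C4 epimers (not isolated) | O=C1C[C@H](CC(CC=C)C2(C)OCCO2)[C@](C)(C(=O)OC)O1 | intermediate
11 | methyl (2R,3S)-3-(2-acetylpent-4-enyl)-2-methyl-5-oxooxolane-2-carboxylate, both C4 epimers | O=C1C[C@H](CC(CC=C)C(C)=O)[C@](C)(C(=O)OC)O1 | intermediate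
12 | methyl (2R,3S)-5-(tert-butyldimethylsilyloxy)-3-[2-(1-(tert-butyldimethylsilyloxy)ethenyl)pent-4-enyl]-2-methyl-2,3-dihydrofuran-2-carboxylate, both C4 epimers | CC(C)(C)[Si](C)(C)OC1=C[C@H](CC(CC=C)C(=C)O[Si](C)(C)C(C)(C)C)[C@](C)(C(=O)OC)O1 | intermediate
13 | methyl (1R,3aR,7aS)-1-methyl-3,5-dioxo-6-(prop-2-enyl)octahydro-2-benzofuran-1-carboxylate, cis-fused, both C4 epimers | O=C1C[C@H]2C(=O)O[C@@](C)(C(=O)OC)[C@H]2CC1CC=C | intermediate
14 | methyl (1R,3aR,6R,7aS)-1-methyl-3,5-dioxo-6-(prop-2-enyl)octahydro-2-benzofuran-1-carboxylate, allyl cis to both ring-fusion substituents | O=C1C[C@H]2C(=O)O[C@@](C)(C(=O)OC)[C@H]2C[C@H]1CC=C | intermediate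
15 | spiro-1,3-dioxolane ketal of 14 at C3 | O1CCOC12C[C@H]3C(=O)O[C@@](C)(C(=O)OC)[C@H]3C[C@H]2CC=C | intermediate
16 | as 15 with (E)-prop-1-enyl at C4 in place of allyl | O1CCOC12C[C@H]3C(=O)O[C@@](C)(C(=O)OC)[C@H]3C[C@H]2/C=C/C | intermediate
17 | hydroxy amide: C3-ketal cyclohexane, C1 C(=O)N(OMe)Me, C6 (R)-C(OH)(CH3)CO2Me, C4 (E)-propenyl, all cis | O1CCOC12C[C@@H](C(=O)N(C)OC)[C@@H]([C@@](C)(O)C(=O)OC)C[C@H]2/C=C/C | intermediate
18 | O-propanoate of 17 | O1CCOC12C[C@@H](C(=O)N(C)OC)[C@@H]([C@@](C)(OC(=O)CC)C(=O)OC)C[C@H]2/C=C/C | intermediate
19 | tetronic acid amide: (5R)-4-hydroxy-3,5-dimethylfuran-2(5H)-on-5-yl at C6, C1 N-methoxy-N-methylamide, C3 ketal | O1CCOC12C[C@@H](C(=O)N(C)OC)[C@@H]([C@@]3(C)OC(=O)C(C)=C3O)C[C@H]2/C=C/C | intermediate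
20 | (E)-5-bromopent-2-ene | C/C=C/CCBr | starting material
21 | ketal ketone: as 19 with (E)-hex-4-enoyl at C1 in place of the amide (not isolated) | O1CCOC12C[C@@H](C(=O)CC/C=C/C)[C@@H]([C@@]3(C)OC(=O)C(C)=C3O)C[C@H]2/C=C/C | intermediate
22 | CNP0546498.1 | C/C=C/CCC(=O)[C@@H]1CC(=O)[C@H](/C=C/C)C[C@@H]1[C@@]1(C)OC(=O)C(C)=C1O | target

**Step count**

Total: 15 steps. Longest linear sequence: 14 steps (4 → 22, steps 2–15); step 1 is a one-step side branch.

**Steps most likely to fail**

Step 8 (anodic ring closure). What may go wrong: loss of the silyl group from the ketene acetal radical cation and reduction back to lactone 11 may outrun C1–C2 bond formation, or the product may be oxidised further at the anode. Fallback: a chemical, inner-sphere oxidative coupling of metal enolates in place of the electrolysis of silyl derivatives. It sets out from 11: LiN(iPr)2 (2.2 equiv) in THF at −78 °C would give the dilithium bis-enolate F1, and Fe(acac)3 (2.2 equiv, −78 °C → rt) would join C1 to C2 in an intramolecular oxidative enolate heterocoupling, the tether from C6 again enforcing the cis ring fusion. The fallback comes back at 13.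

Step 5 (Michael addition). What may go wrong: proton transfer from C5 of the enoate to the enolate may compete with conjugate addition, and the facial selectivity at C6 may be poor or opposite to that expected. Fallback: the geometry of the acceptor is changed, because in the lithium-bridged transition state a (Z)-enoate has to present the other face of C6. It sets out from 4: alkylation with commercial methyl 4-bromobut-2-ynoate (NaH, THF) would give 1-allyl 6-methyl 2-acetylhex-4-ynedioate F2; decarboxylative allylation (Pd(PPh3)4, THF) would give methyl 5-acetyloct-7-en-2-ynoate F3; ketalisation as in step 4 would give methyl 5-(2-methyl-1,3-dioxolan-2-yl)oct-7-en-2-ynoate F4; semi-hydrogenation (H2, Pd/CaCO3 poisoned with Pb(OAc)2, quinoline, stopped after one equivalent) would give methyl (Z)-5-(2-methyl-1,3-dioxolan-2-yl)octa-2,7-dienoate F5. Michael addition of the enolate of 3 to F5 under the conditions of step 5 comes back at 9.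

Step 7 (double enolisation and silylation). What may go wrong: the dienolate may condense with itself (aldol or Claisen type) before it is silylated, the ketone may be deprotonated at C4, or the bis-silyl compound may hydrolyse on isolation. Fallback: the two enol derivatives are made one after the other by two different kinds of enolisation, so that no dianion is formed. It sets out from 11: soft enolisation with TBSOTf (1.1 equiv) and Et3N in CH2Cl2 at −78 °C, where the silyl triflate activates the ketone long before the lactone and the amine takes the proton from the unhindered methyl group, would give the mono-silyl enol ether F6. Deprotonation of the lactone alone with LiN(iPr)2 (1.1 equiv, THF, −78 °C) and silylation with TBSCl/DMPU comes back at 12.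

**Further compounds**

F1 | step 8 | dilithium bis-enolate of 11 (lactone C1 enolate and ketone C2 enolate) | [Li]OC1=C[C@H](CC(CC=C)C(=C)O[Li])[C@](C)(C(=O)OC)O1
F2 | step 5 | 1-allyl 6-methyl 2-acetylhex-4-ynedioate | CC(=O)C(CC#CC(=O)OC)C(=O)OCC=C
F3 | step 5 | methyl 5-acetyloct-7-en-2-ynoate | CC(=O)C(CC=C)CC#CC(=O)OC
F4 | step 5 | methyl 5-(2-methyl-1,3-dioxolan-2-yl)oct-7-en-2-ynoate | CC1(OCCO1)C(CC=C)CC#CC(=O)OC
F5 | step 5 | methyl (Z)-5-(2-methyl-1,3-dioxolan-2-yl)octa-2,7-dienoate | CC1(OCCO1)C(CC=C)C/C=C\C(=O)OC
F6 | step 7 | methyl (2R,3S)-3-[2-(1-(tert-butyldimethylsilyloxy)ethenyl)pent-4-enyl]-2-methyl-5-oxooxolane-2-carboxylate | O=C1C[C@H](CC(CC=C)C(=C)O[Si](C)(C)C(C)(C)C)[C@](C)(C(=O)OC)O1
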